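The butenolide (ring C) is cut at its C3–C4 bond. C4 with its hydroxyphenyl ring (ring A) and the exocyclic CH2 with its phenol ring (ring B) then prove to be two identical 4-oxybenzyl arms on C5, which is therefore a prochiral centre of a dibenzylglycolate. A carbene on a chiral dirhodium carboxamidate inserts into one benzylic C–H bond of one arm only. That single operation forms C3–C4, closes the lactone, fixes C5 and makes rings A and B chemically different for the later prenylation of ring B. The precursor is the achiral diazoacetate of methyl 2,2-bis(4-benzyloxybenzyl)glycolate.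

Key step: step 4

Remark (numbering): the lactone is numbered O1, C2 (carbonyl), C3, C4 (aryl-bearing), C5 (quaternary); ring A is the aryl group on C4, ring B the aryl group of the C5 benzyl substituent, ring C the lactone.
Remark (assumption): which arm the (4S)-configured catalyst selects cannot be predicted with certainty for a carbinol carbon without hydrogen; the configuration is to be checked on iodide 16 (anomalous dispersion), and the mirror-image (4R) catalyst would be used unchanged if the other arm reacts.
Remark (stoichiometry): step 1 builds both benzyl arms of 5 from chloride 1, so two equivalents of the Grignard reagent 3 made from 1 are consumed per molecule of oxalate 2.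

Step 1
Reactants: 1 4-(benzyloxy)benzyl chloride; 2 dimethyl oxalate
Product: 5 methyl 2-[4-(benzyloxy)benzyl]-3-[4-(benzyloxy)phenyl]-2-hydroxypropanoate, via benzylic Grignard reagent 3 (not isolated), via arylpyruvate ester 4 (not isolated)
Conditions: 1 (2.2 equiv), Mg turnings (1,2-dibromoethane activation), 2-MeTHF, 0 °C to rt, slow addition of 1; the solution of 3 then added to 2 (1.0 equiv) in THF, −78 °C to rt; aq. NH4Cl
Reagents that add atoms: [4-(benzyloxy)benzyl]magnesium chloride (second equivalent of Grignard reagent 3, made in the flask from 1), Cl[Mg]Cc1ccc(OCc2ccccc2)cc1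
Why: Grignard formation followed by twofold addition of 3 at one carbonyl carbon of the oxalate (Grignard addition to an ester), in which the first equivalent gives by addition–elimination the very electrophilic alpha-keto ester 4 and the second equivalent adds to its ketone in the keto form before it can enolise and faster than to the remaining ester, which is then shielded by the neighbouring magnesium alkoxide; no stereocenter is formed because the two arms are identical.

Step 2
Reactants: 5 methyl 2-[4-(benzyloxy)benzyl]-3-[4-(benzyloxy)phenyl]-2-hydroxypropanoate; 6 bromoacetyl bromide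
Product: 7 methyl 2-[4-(benzyloxy)benzyl]-3-[4-(benzyloxy)phenyl]-2-(bromoacetoxy)propanoate
Conditions: PhNMe2, CH2Cl2, 0 °C to rt
Reagents that add atoms: none
Why: O-acylation of a hindered tertiary alcohol by a small, highly reactive acid bromide (esterification), with a weakly nucleophilic aniline base that takes up HBr without displacing the alpha-bromide.

Step 3
Reactants: 7 methyl 2-[4-(benzyloxy)benzyl]-3-[4-(benzyloxy)phenyl]-2-(bromoacetoxy)propanoate
Product: 9 methyl 2-[4-(benzyloxy)benzyl]-3-[4-(benzyloxy)phenyl]-2-(diazoacetoxy)propanoate, via N-alkylated ditosylhydrazine 8 (not isolated)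
Conditions: TsNHNHTs (2 equiv), DBU (5 equiv), THF, 0 °C
Reagents that add atoms: N,N'-ditosylhydrazine, Cc1ccc(cc1)S(=O)(=O)NNS(=O)(=O)c1ccc(C)cc1
Why: Diazoacetate synthesis by the ditosylhydrazine method, in which the sulfonylhydrazide anion is alkylated by the alpha-bromo ester and two base-induced losses of toluenesulfinate (Bamford–Stevens-type elimination) leave the diazo group under conditions that spare the methyl ester and the benzyl ethers.

Step 4
Reactants: 9 methyl 2-[4-(benzyloxy)benzyl]-3-[4-(benzyloxy)phenyl]-2-(diazoacetoxy)propanoate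
Product: 10 methyl (2R,3R)-2-[4-(benzyloxy)benzyl]-3-[4-(benzyloxy)phenyl]-5-oxooxolane-2-carboxylate
Conditions: Rh2(4S-MPPIM)4 (dirhodium tetrakis[methyl (4S)-2-oxo-1-(3-phenylpropanoyl)imidazolidine-4-carboxylate], 1 mol %), CH2Cl2, reflux, 9 added by syringe pump over 10 h
Reagents that add atoms: none
Why: Loss of dinitrogen on the divalent rhodium dimer gives an electrophilic carbene at the future C3, which inserts into a benzylic C–H bond of one arm through a concerted, asynchronous three-centre transition state in which the hydrogen migrates with partial hydride character; the closest known reaction type is the enantioselective intramolecular C–H insertion of alkyl diazoacetates on chiral dirhodium carboxamidates, including desymmetrisations of diazoacetates with two enantiotopic alkyl groups and benzylic insertion of 2-arylethyl diazoacetates. Ring C closes as a five-membered lactone by 1,5-insertion, the new C3–C4 bond joining the carbene carbon to the carbon beta to the ester oxygen. C5 becomes stereogenic through the catalyst's choice between the two enantiotopic benzyl arms (ligand ester groups flanking the carbene admit one arm), and C4 through the choice between the two diastereotopic hydrogens of that arm, which should place the aryl group trans to the spectator benzyl group; C4 is made trigonal in step 6, so both C4 epimers converge. The step needs arm selection, insertion in preference to aromatic cycloaddition, ester-carbonyl ylide formation and carbene dimerisation; the less electrophilic carboxamidate carbene, the para-oxygen activation of all four candidate C–H bonds (which offsets the electron-withdrawing ester on C5), the absence of hydrogen on C5 (no four-membered lactone) and slow addition secure these.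

Step 5
Reactants: 10 methyl (2R,3R)-2-[4-(benzyloxy)benzyl]-3-[4-(benzyloxy)phenyl]-5-oxooxolane-2-carboxylate
Product: 12 methyl (2R,3S)-2-[4-(benzyloxy)benzyl]-3-[4-(benzyloxy)phenyl]-4-hydroxy-5-oxooxolane-2-carboxylate (mixture of epimers at the carbinol carbon), via potassium enolate 11 (not isolated)
Conditions: KN(SiMe3)2, THF, −78 °C; then 2-(phenylsulfonyl)-3-phenyloxaziridine, −78 °C; aq. NH4Cl
Reagents that add atoms: 2-(phenylsulfonyl)-3-phenyloxaziridine, O=S(=O)(c1ccccc1)N1OC1c1ccccc1
Why: Enolate hydroxylation with an N-sulfonyloxaziridine (Davis oxidation), C3 being the only enolisable position because C5 is quaternary and C4–H is not alpha to a carbonyl group; the configuration of the new carbinol carbon is irrelevant since it is oxidised in step 6.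

Step 6
Reactants: 12 methyl (2R,3S)-2-[4-(benzyloxy)benzyl]-3-[4-(benzyloxy)phenyl]-4-hydroxy-5-oxooxolane-2-carboxylate
Product: 14 methyl (2R)-2-[4-(benzyloxy)benzyl]-3-[4-(benzyloxy)phenyl]-4-hydroxy-5-oxo-2,5-dihydrofuran-2-carboxylate, via dioxo lactone 13 (not isolated)
Conditions: Dess–Martin periodinane (1.2 equiv), NaHCO3, CH2Cl2, 0 °C to rt; aq. Na2S2O3
Reagents that add atoms: none
Why: Dess–Martin oxidation of the secondary alpha-hydroxy lactone gives the 2,3-dioxo lactone, which tautomerises to the aryl-conjugated C3 enol and thereby erases the C4 stereocenter, while quaternary C5 cannot epimerise under these non-hydrolytic conditions.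

Step 7
Reactants: 14 methyl (2R)-2-[4-(benzyloxy)benzyl]-3-[4-(benzyloxy)phenyl]-4-hydroxy-5-oxo-2,5-dihydrofuran-2-carboxylate
Product: 15 methyl (2R)-4-hydroxy-2-(4-hydroxybenzyl)-3-(4-hydroxyphenyl)-5-oxo-2,5-dihydrofuran-2-carboxylate
Conditions: H2 (1 atm), Pd/C (palladium on carbon, 10 wt %), EtOAc–MeOH, rt
Reagents that add atoms: none
Why: Catalytic hydrogenolysis of two aryl benzyl ethers, which leaves the tetrasubstituted conjugated enol double bond and the non-benzylic C5–O1 bond untouched at atmospheric pressure.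

Step 8
Reactants: 15 methyl (2R)-4-hydroxy-2-(4-hydroxybenzyl)-3-(4-hydroxyphenyl)-5-oxo-2,5-dihydrofuran-2-carboxylate
Product: 16 methyl (2R)-4-hydroxy-2-(4-hydroxy-3-iodobenzyl)-3-(4-hydroxyphenyl)-5-oxo-2,5-dihydrofuran-2-carboxylate
Conditions: N-iodosuccinimide (1.0 equiv), TsOH·H2O (10 mol %), MeCN, −20 to 0 °C
Reagents that add atoms: N-iodosuccinimide, O=C1CCC(=O)N1I
Why: Acid-catalysed electrophilic aromatic iodination with both phenols un-ionised, in which ring B, a para-alkylphenol, reacts ortho to its hydroxyl group while ring A is deactivated by conjugation through C4=C3 with the lactone carbonyl and the fully substituted, hindered C4 is a poor site for attack; one equivalent of reagent at low temperature limits double iodination.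

Step 9
Reactants: 16 methyl (2R)-4-hydroxy-2-(4-hydroxy-3-iodobenzyl)-3-(4-hydroxyphenyl)-5-oxo-2,5-dihydrofuran-2-carboxylate
Product: 17 methyl (2R)-4-(tert-butyldimethylsilyloxy)-2-[4-(tert-butyldimethylsilyloxy)-3-iodobenzyl]-3-[4-(tert-butyldimethylsilyloxy)phenyl]-5-oxo-2,5-dihydrofuran-2-carboxylate
Conditions: TBSCl (4 equiv), imidazole, DMF, rt
Reagents that add atoms: tert-butyldimethylsilyl chloride, CC(C)(C)[Si](C)(C)Cl
Why: Standard O-silylation of two phenols and the acidic enol hydroxyl, giving groups that tolerate the neutral coupling and the near-neutral oxidation ahead and that are cleaved by buffered fluoride.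

Step 10
Reactants: 17 methyl (2R)-4-(tert-butyldimethylsilyloxy)-2-[4-(tert-butyldimethylsilyloxy)-3-iodobenzyl]-3-[4-(tert-butyldimethylsilyloxy)phenyl]-5-oxo-2,5-dihydrofuran-2-carboxylate; 18 tributyl(3-methylbut-2-en-1-yl)stannane
Product: 19 methyl (2R)-4-(tert-butyldimethylsilyloxy)-2-[4-(tert-butyldimethylsilyloxy)-3-(3-methylbut-2-en-1-yl)benzyl]-3-[4-(tert-butyldimethylsilyloxy)phenyl]-5-oxo-2,5-dihydrofuran-2-carboxylate
Conditions: Pd(PPh3)4 (5 mol %), DMF (degassed), 90 °C
Reagents that add atoms: none
Why: Stille coupling of an aryl iodide with an allylic stannane under neutral anhydrous conditions (oxidative addition to zerovalent palladium, transmetalation, reductive elimination at the less substituted allyl terminus) gives the linear prenyl arene and leaves silyl ethers, ester and lactone untouched.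

Step 11
Reactants: 19 methyl (2R)-4-(tert-butyldimethylsilyloxy)-2-[4-(tert-butyldimethylsilyloxy)-3-(3-methylbut-2-en-1-yl)benzyl]-3-[4-(tert-butyldimethylsilyloxy)phenyl]-5-oxo-2,5-dihydrofuran-2-carboxylate
Product: 20 methyl (2R)-4-(tert-butyldimethylsilyloxy)-2-{4-(tert-butyldimethylsilyloxy)-3-[((2R)-3,3-dimethyloxiran-2-yl)methyl]benzyl}-3-[4-(tert-butyldimethylsilyloxy)phenyl]-5-oxo-2,5-dihydrofuran-2-carboxylate
Conditions: D-fructose-derived Shi ketone (1,2:4,5-di-O-isopropylidene-β-D-erythro-hexo-2,3-diulo-2,6-pyranose, 1.5 equiv), Oxone (2KHSO5·KHSO4·K2SO4), NaHCO3, Bu4NHSO4 (cat.), MeCN–aq. Na2EDTA, 0 °C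
Reagents that add atoms: potassium peroxymonosulfate (active component of Oxone), [K+].[O-]S(=O)(=O)OO
Why: Shi epoxidation, in which the chiral dioxirane formed from the ketone transfers oxygen to the electron-rich trisubstituted alkene through the spiro transition state that gives the (R)-epoxide from a 2-methylbut-2-enyl group with this ketone enantiomer, while the tetrasubstituted, ester-conjugated, silyl-shielded C3=C4 bond is far less reactive; the bicarbonate-buffered protocol with a full equivalent of ketone is chosen to spare the aryl and enol silyl ethers.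

Step 12
Reactants: 20 methyl (2R)-4-(tert-butyldimethylsilyloxy)-2-{4-(tert-butyldimethylsilyloxy)-3-[((2R)-3,3-dimethyloxiran-2-yl)methyl]benzyl}-3-[4-(tert-butyldimethylsilyloxy)phenyl]-5-oxo-2,5-dihydrofuran-2-carboxylate
Product: 21 methyl (2R)-2-{3-[((2R)-3,3-dimethyloxiran-2-yl)methyl]-4-hydroxybenzyl}-4-hydroxy-3-(4-hydroxyphenyl)-5-oxo-2,5-dihydrofuran-2-carboxylate
Conditions: Bu4NF–AcOH (1:1, 4 equiv), THF, 0 °C; pH 7 phosphate buffer work-up
Reagents that add atoms: none
Why: Fluoride-induced cleavage of three silicon–oxygen bonds (aryl and enol silyl ethers are the most fluoride-labile), buffered with acetic acid so that no free phenoxide is present to open the neighbouring epoxide, with both stereocenters left untouched.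

Compound list
1 | 4-(benzyloxy)benzyl chloride | ClCc1ccc(OCc2ccccc2)cc1 | starting material
2 | dimethyl oxalate | COC(=O)C(=O)OC | starting material
3 | [4-(benzyloxy)benzyl]magnesium chloride | Cl[Mg]Cc1ccc(OCc2ccccc2)cc1 | intermediate
4 | methyl 3-[4-(benzyloxy)phenyl]-2-oxopropanoate | COC(=O)C(=O)Cc1ccc(OCc2ccccc2)cc1 | intermediate
5 | methyl 2-[4-(benzyloxy)benzyl]-3-[4-(benzyloxy)phenyl]-2-hydroxypropanoate | COC(=O)C(O)(Cc1ccc(OCc2ccccc2)cc1)Cc1ccc(OCc2ccccc2)cc1 | intermediate
6 | bromoacetyl bromide | BrCC(=O)Br | starting material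
7 | methyl 2-[4-(benzyloxy)benzyl]-3-[4-(benzyloxy)phenyl]-2-(bromoacetoxy)propanoate | COC(=O)C(Cc1ccc(OCc2ccccc2)cc1)(Cc1ccc(OCc2ccccc2)cc1)OC(=O)CBr | intermediate
8 | methyl 2-[4-(benzyloxy)benzyl]-3-[4-(benzyloxy)phenyl]-2-{[1,2-bis(4-methylphenylsulfonyl)hydrazin-1-yl]acetoxy}propanoate | COC(=O)C(Cc1ccc(OCc2ccccc2)cc1)(Cc1ccc(OCc2ccccc2)cc1)OC(=O)CN(NS(=O)(=O)c1ccc(C)cc1)S(=O)(=O)c1ccc(C)cc1 | intermediate
9 | methyl 2-[4-(benzyloxy)benzyl]-3-[4-(benzyloxy)phenyl]-2-(diazoacetoxy)propanoate (achiral, two enantiotopic arms) | COC(=O)C(Cc1ccc(OCc2ccccc2)cc1)(Cc1ccc(OCc2ccccc2)cc1)OC(=O)C=[N+]=[N-] | intermediate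
10 | methyl (2R,3R)-2-[4-(benzyloxy)benzyl]-3-[4-(benzyloxy)phenyl]-5-oxooxolane-2-carboxylate (4R,5R in lactone numbering; C4 aryl trans to the C5 benzyl group) | COC(=O)[C@]1(Cc2ccc(OCc3ccccc3)cc2)OC(=O)C[C@@H]1c1ccc(OCc2ccccc2)cc1 | intermediate
11 | potassium enolate of 10 (C2–C3 enolate, C4 and C5 as in 10) | COC(=O)[C@]1(Cc2ccc(OCc3ccccc3)cc2)OC([O-])=C[C@@H]1c1ccc(OCc2ccccc2)cc1.[K+] | intermediate
12 | methyl (2R,3S)-2-[4-(benzyloxy)benzyl]-3-[4-(benzyloxy)phenyl]-4-hydroxy-5-oxooxolane-2-carboxylate (same spatial arrangement at C4 and C5 as in 10; carbinol carbon C3 as a mixture of epimers) | COC(=O)[C@]1(Cc2ccc(OCc3ccccc3)cc2)OC(=O)C(O)[C@@H]1c1ccc(OCc2ccccc2)cc1 | intermediate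
13 | methyl (2R)-2-[4-(benzyloxy)benzyl]-3-[4-(benzyloxy)phenyl]-4,5-dioxooxolane-2-carboxylate (C4 epimerisable) | COC(=O)[C@]1(Cc2ccc(OCc3ccccc3)cc2)OC(=O)C(=O)C1c1ccc(OCc2ccccc2)cc1 | intermediate
14 | methyl (2R)-2-[4-(benzyloxy)benzyl]-3-[4-(benzyloxy)phenyl]-4-hydroxy-5-oxo-2,5-dihydrofuran-2-carboxylate | COC(=O)[C@]1(Cc2ccc(OCc3ccccc3)cc2)OC(=O)C(O)=C1c1ccc(OCc2ccccc2)cc1 | intermediate
15 | methyl (2R)-4-hydroxy-2-(4-hydroxybenzyl)-3-(4-hydroxyphenyl)-5-oxo-2,5-dihydrofuran-2-carboxylate | COC(=O)[C@]1(Cc2ccc(O)cc2)OC(=O)C(O)=C1c1ccc(O)cc1 | intermediate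
16 | methyl (2R)-4-hydroxy-2-(4-hydroxy-3-iodobenzyl)-3-(4-hydroxyphenyl)-5-oxo-2,5-dihydrofuran-2-carboxylate | COC(=O)[C@]1(Cc2ccc(O)c(I)c2)OC(=O)C(O)=C1c1ccc(O)cc1 | intermediate
17 | tris(tert-butyldimethylsilyl) ether of 16 (both phenols and the enol oxygen silylated) | COC(=O)[C@]1(Cc2ccc(O[Si](C)(C)C(C)(C)C)c(I)c2)OC(=O)C(O[Si](C)(C)C(C)(C)C)=C1c1ccc(O[Si](C)(C)C(C)(C)C)cc1 | intermediate
18 | tributyl(3-methylbut-2-en-1-yl)stannane | CCCC[Sn](CCCC)(CCCC)CC=C(C)C | starting material
19 | methyl (2R)-4-(tert-butyldimethylsilyloxy)-2-[4-(tert-butyldimethylsilyloxy)-3-(3-methylbut-2-en-1-yl)benzyl]-3-[4-(tert-butyldimethylsilyloxy)phenyl]-5-oxo-2,5-dihydrofuran-2-carboxylate | COC(=O)[C@]1(Cc2ccc(O[Si](C)(C)C(C)(C)C)c(CC=C(C)C)c2)OC(=O)C(O[Si](C)(C)C(C)(C)C)=C1c1ccc(O[Si](C)(C)C(C)(C)C)cc1 | intermediate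
20 | methyl (2R)-4-(tert-butyldimethylsilyloxy)-2-{4-(tert-butyldimethylsilyloxy)-3-[((2R)-3,3-dimethyloxiran-2-yl)methyl]benzyl}-3-[4-(tert-butyldimethylsilyloxy)phenyl]-5-oxo-2,5-dihydrofuran-2-carboxylate | COC(=O)[C@]1(Cc2ccc(O[Si](C)(C)C(C)(C)C)c(C[C@H]3OC3(C)C)c2)OC(=O)C(O[Si](C)(C)C(C)(C)C)=C1c1ccc(O[Si](C)(C)C(C)(C)C)cc1 | intermediate
21 | methyl (2R)-2-{3-[((2R)-3,3-dimethyloxiran-2-yl)methyl]-4-hydroxybenzyl}-4-hydroxy-3-(4-hydroxyphenyl)-5-oxo-2,5-dihydrofuran-2-carboxylate | COC(=O)[C@]1(Cc2ccc(O)c(C[C@H]3OC3(C)C)c2)OC(=O)C(O)=C1c1ccc(O)cc1 | target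

Total step count: 12. Longest linear sequence: 12 steps, from 1 to 21 (6 and 18 are purchased and enter in steps 2 and 10).

Steps most likely to fail

Step 4. What may go wrong: insufficient discrimination between the two enantiotopic arms, or diversion of the carbene into aromatic cycloaddition, ylide formation at the ester carbonyl or dimerisation. The fallback builds ring C by an aldol reaction instead of a carbene insertion and sets out from Grignard reagent 3 and oxalate 2. Inverse addition of 3 to an excess of 2 at −78 °C with a cold quench stops at the arylpyruvate ester 4, which is isolated this time. DBU in MeCN then brings about the known homo-aldol addition of the enolate of 4 to the ketone of a second molecule. The resulting tertiary alkoxide lactonises onto the ester of the donor half, and enolisation gives the racemic enol bis(benzyl ether) F1. Preparative chromatography on a polysaccharide chiral stationary phase separates the enantiomers, and the (R)-enantiomer is 14, where the route is rejoined before step 7.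

Step 8. What may go wrong: loss of site selectivity (attack on ring A or at the enol carbon C4) or double iodination of ring B. The fallback halogenates at the ether stage, before the phenols are freed, and sets out from 14. Acetylation of the enol hydroxyl (Ac2O, pyridine) gives the enol acetate F2, in which the C3=C4 bond and ring A are both further deactivated. NBS in MeCN brominates ring B ortho to its benzyloxy group, giving the aryl bromide F3; aryl ethers halogenate more slowly and more selectively than phenols, and the bromo ether resists a second substitution. BCl3 with pentamethylbenzene in CH2Cl2 at −78 °C removes both benzyl groups without touching the carbon–bromine bond, and NH3 in MeOH at 0 °C in the same operation cleaves the activated enol acetate, giving the bromo triol F4. Threefold silylation as in step 9 gives the tris(silyl ether) bromide F5, and Stille coupling with 18 (Pd(PPh3)4, DMF, 100 °C) comes back to the route at 19.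

Step 12. What may go wrong: intramolecular opening of the epoxide by the freshly liberated ring-B phenol or phenoxide during fluoride treatment or work-up, giving a cyclic ether. The fallback frees the hydroxyl groups with light instead of a reagent and sets out from 16. Alkylation of the three hydroxyl groups with 2-nitrobenzyl bromide and K2CO3 in acetone gives the tris(2-nitrobenzyl) ether iodide F6. Stille coupling with 18 as in step 10 gives the prenyl arene F7, and Shi epoxidation, which may now be run under the usual carbonate-buffered catalytic conditions because the ethers are base-stable, gives the epoxide F8. Irradiation at 365 nm in MeCN–pH 7 buffer releases the three hydroxyl groups as neutral OH groups through the aci-nitro pathway, without acid, base or fluoride, and arrives at 21.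

Further compounds
F1 | step 4 | racemic methyl 2-[4-(benzyloxy)benzyl]-3-[4-(benzyloxy)phenyl]-4-hydroxy-5-oxo-2,5-dihydrofuran-2-carboxylate | COC(=O)C1(Cc2ccc(OCc3ccccc3)cc2)OC(=O)C(O)=C1c1ccc(OCc2ccccc2)cc1
F2 | step 8 | methyl (2R)-4-acetoxy-2-[4-(benzyloxy)benzyl]-3-[4-(benzyloxy)phenyl]-5-oxo-2,5-dihydrofuran-2-carboxylate | COC(=O)[C@]1(Cc2ccc(OCc3ccccc3)cc2)OC(=O)C(OC(C)=O)=C1c1ccc(OCc2ccccc2)cc1
F3 | step 8 | methyl (2R)-4-acetoxy-2-[4-(benzyloxy)-3-bromobenzyl]-3-[4-(benzyloxy)phenyl]-5-oxo-2,5-dihydrofuran-2-carboxylate | COC(=O)[C@]1(Cc2ccc(OCc3ccccc3)c(Br)c2)OC(=O)C(OC(C)=O)=C1c1ccc(OCc2ccccc2)cc1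
F4 | step 8 | methyl (2R)-2-(3-bromo-4-hydroxybenzyl)-4-hydroxy-3-(4-hydroxyphenyl)-5-oxo-2,5-dihydrofuran-2-carboxylate | COC(=O)[C@]1(Cc2ccc(O)c(Br)c2)OC(=O)C(O)=C1c1ccc(O)cc1
F5 | step 8 | tris(tert-butyldimethylsilyl) ether of F4 | COC(=O)[C@]1(Cc2ccc(O[Si](C)(C)C(C)(C)C)c(Br)c2)OC(=O)C(O[Si](C)(C)C(C)(C)C)=C1c1ccc(O[Si](C)(C)C(C)(C)C)cc1
F6 | step 12 | methyl (2R)-2-[3-iodo-4-(2-nitrobenzyloxy)benzyl]-4-(2-nitrobenzyloxy)-3-[4-(2-nitrobenzyloxy)phenyl]-5-oxo-2,5-dihydrofuran-2-carboxylate | COC(=O)[C@]1(Cc2ccc(OCc3ccccc3[N+](=O)[O-])c(I)c2)OC(=O)C(OCc2ccccc2[N+](=O)[O-])=C1c1ccc(OCc2ccccc2[N+](=O)[O-])cc1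
F7 | step 12 | methyl (2R)-2-[3-(3-methylbut-2-en-1-yl)-4-(2-nitrobenzyloxy)benzyl]-4-(2-nitrobenzyloxy)-3-[4-(2-nitrobenzyloxy)phenyl]-5-oxo-2,5-dihydrofuran-2-carboxylate | COC(=O)[C@]1(Cc2ccc(OCc3ccccc3[N+](=O)[O-])c(CC=C(C)C)c2)OC(=O)C(OCc2ccccc2[N+](=O)[O-])=C1c1ccc(OCc2ccccc2[N+](=O)[O-])cc1
F8 | step 12 | methyl (2R)-2-{3-[((2R)-3,3-dimethyloxiran-2-yl)methyl]-4-(2-nitrobenzyloxy)benzyl}-4-(2-nitrobenzyloxy)-3-[4-(2-nitrobenzyloxy)phenyl]-5-oxo-2,5-dihydrofuran-2-carboxylate | COC(=O)[C@]1(Cc2ccc(OCc3ccccc3[N+](=O)[O-])c(C[C@H]3OC3(C)C)c2)OC(=O)C(OCc2ccccc2[N+](=O)[O-])=C1c1ccc(OCc2ccccc2[N+](=O)[O-])cc1
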